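**Retrosynthetic overview**
- Ring B is formed last. One operation disconnects C7–C8 and C9–C11: an anti-selective alkylative cyclization of a ring-A alkynal (C10–C≡C–CH3 and C5–CH(OSiEt3)–CHO) with a side-chain B-alkyl borane.
- Enabling feature: the tetrasubstituted C8=C9 olefin of ring B carries C7 (carbinol carbon) and C11 (first side-chain carbon) trans to each other, with the C17 methyl and C10 as the other pair. This is the retron of an anti addition of an aldehyde carbon and an alkyl group across a C8≡C9 alkyne tethered through C10–C5–C6.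
- Ring A is bought as 2,4,4-trimethylcyclohex-2-en-1-one: CBS reduction sets the C1 carbinol, a [2,3]-Wittig rearrangement sets C5 and C6, and an iron-hydride HAT alkynylation sets the quaternary C10.
- The side chain comes from (2E)-3-methylpent-2-en-4-yn-1-ol; the end game is desilylation, bis-acetylation and desilylation.

Key step: step 10

Remark on the chemistry: labdane numbering is used for all intermediates (C1–C5 and C10 = ring A; C6–C9 complete ring B; C17 = methyl on C8; C11–C16 = side chain). Compounds 1 and 10 and trimethyl[(phenylsulfonyl)ethynyl]silane are taken as purchasable.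

Step 1
Reactants: 1 2,4,4-trimethylcyclohex-2-en-1-one
Product: 2 (1R)-2,4,4-trimethylcyclohex-2-en-1-ol
Conditions: (S)-2-methyl-CBS-oxazaborolidine (10 mol %), BH3·SMe2, THF, −20 °C; MeOH quench
Reagents that add atoms: none
Why: Corey–Bakshi–Shibata reduction, in which the oxazaborolidine–borane complex delivers hydride to one carbonyl face with the olefinic carbon acting as the large group, should give the (R)-allylic alcohol by 1,2-reduction (the enantiomeric catalyst is used if the sense proves opposite).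

Step 2
Reactants: 2 (1R)-2,4,4-trimethylcyclohex-2-en-1-ol
Product: 3 ethyl {[(1R)-2,4,4-trimethylcyclohex-2-en-1-yl]oxy}acetate
Conditions: Rh2(OAc)4 (1 mol %), ethyl diazoacetate (slow addition), CH2Cl2, rt
Reagents that add atoms: ethyl diazoacetate, CCOC(=O)C=[N+]=[N-]
Why: Rhodium-carbenoid O–H insertion into an allylic alcohol is a standard entry to allyloxyacetates, should outrun cyclopropanation of the hindered trisubstituted olefin, and leaves the carbinol centre untouched.

Step 3
Reactants: 3 ethyl {[(1R)-2,4,4-trimethylcyclohex-2-en-1-yl]oxy}acetate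
Product: 4 ethyl (2S)-2-hydroxy-2-[(1S)-2,6,6-trimethylcyclohex-2-en-1-yl]acetate
Conditions: LiN(i-Pr)2 (1.2 equiv), THF, −78 to −20 °C; aq. NH4Cl
Reagents that add atoms: none
Why: [2,3]-Wittig rearrangement of the ester enolate forms C5–C6 on the ring face from which the C1–O bond departs (suprafacial transfer, sets C5), and the envelope transition state with the enolate group exo, away from ring A and its C4 gem-dimethyl group, should set C6 as S.

Step 4
Reactants: 4 ethyl (2S)-2-hydroxy-2-[(1S)-2,6,6-trimethylcyclohex-2-en-1-yl]acetate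
Product: 6 ethyl (2S)-2-[(1S,2S)-2-ethynyl-2,6,6-trimethylcyclohexyl]-2-hydroxyacetate, via trimethylsilylalkyne 5 (not isolated)
Conditions: Fe(acac)3 (30 mol %), PhSiH3, trimethyl[(phenylsulfonyl)ethynyl]silane, EtOH, 60 °C; then K2CO3, EtOH, rt
Reagents that add atoms: trimethyl[(phenylsulfonyl)ethynyl]silane, C[Si](C)(C)C#CS(=O)(=O)c1ccccc1
Why: Iron-hydride hydrogen-atom-transfer (Mukaiyama-type) hydroalkynylation puts H on C1 and lets the tertiary C10 radical substitute the sulfonyl group of the alkynyl sulfone (addition, then loss of PhSO2 radical); equatorial attack, away from the syn-axial C4 methyl and trans to the C5 side chain, should set C10 with its methyl axial, and ethanolysis then removes the silyl group.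

Step 5
Reactants: 6 ethyl (2S)-2-[(1S,2S)-2-ethynyl-2,6,6-trimethylcyclohexyl]-2-hydroxyacetate
Product: 7 ethyl (2S)-2-hydroxy-2-[(1S,2S)-2,6,6-trimethyl-2-(prop-1-yn-1-yl)cyclohexyl]acetate
Conditions: LiN(i-Pr)2 (2.05 equiv), THF, −78 °C; MeI (1.1 equiv), DMPU, −78 to −10 °C; aq. NH4Cl
Reagents that add atoms: iodomethane, CI
Why: Alkylation of a lithium acetylide: the O–H and then the sp C–H are deprotonated before the ester α-C–H (which sits next to the alkoxide), so C-methylation of the acetylide should occur without touching C6.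

Step 6
Reactants: 7 ethyl (2S)-2-hydroxy-2-[(1S,2S)-2,6,6-trimethyl-2-(prop-1-yn-1-yl)cyclohexyl]acetate
Product: 8 ethyl (2S)-2-[(triethylsilyl)oxy]-2-[(1S,2S)-2,6,6-trimethyl-2-(prop-1-yn-1-yl)cyclohexyl]acetate
Conditions: Et3SiOTf, 2,6-lutidine, CH2Cl2, −78 to 0 °C
Reagents that add atoms: triethylsilyl trifluoromethanesulfonate, CC[Si](CC)(CC)OS(=O)(=O)C(F)(F)F
Why: Silyl triflate silylation with a hindered pyridine base is the standard way to protect a congested secondary alcohol and creates no stereocentre.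

Step 7
Reactants: 8 ethyl (2S)-2-[(triethylsilyl)oxy]-2-[(1S,2S)-2,6,6-trimethyl-2-(prop-1-yn-1-yl)cyclohexyl]acetate
Product: 9 (2S)-2-[(triethylsilyl)oxy]-2-[(1S,2S)-2,6,6-trimethyl-2-(prop-1-yn-1-yl)cyclohexyl]acetaldehyde
Conditions: i-Bu2AlH (1.1 equiv), CH2Cl2, −78 °C; aq. KNaC4H4O6 work-up
Reagents that add atoms: none
Why: Partial ester reduction with i-Bu2AlH stops at the aldehyde because the α-alkoxy tetrahedral aluminium hemiacetal persists at −78 °C, and the base-free conditions should not epimerise C6.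

Step 8
Reactants: 10 (2E)-3-methylpent-2-en-4-yn-1-ol
Product: 11 tert-butyl{[(2E)-3-methylpent-2-en-4-yn-1-yl]oxy}diphenylsilane
Conditions: t-BuPh2SiCl, imidazole, DMF, rt
Reagents that add atoms: tert-butyl(chloro)diphenylsilane, CC(C)(C)[Si](Cl)(c1ccccc1)c1ccccc1
Why: Standard silylation of a primary allylic alcohol gives a robust ether that survives every later step until the final fluoride treatment.

Step 9
Reactants: 11 tert-butyl{[(2E)-3-methylpent-2-en-4-yn-1-yl]oxy}diphenylsilane
Product: 12 tert-butyl{[(2E)-3-methylpenta-2,4-dien-1-yl]oxy}diphenylsilane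
Conditions: H2 (1 atm), Pd on CaCO3 poisoned with Pb(OAc)2, quinoline, hexane, rt
Reagents that add atoms: none
Why: Lindlar-type semi-hydrogenation reduces the terminal alkyne to the vinyl group and should leave the trisubstituted olefin and its E geometry unchanged.

Step 10
Reactants: 9 (2S)-2-[(triethylsilyl)oxy]-2-[(1S,2S)-2,6,6-trimethyl-2-(prop-1-yn-1-yl)cyclohexyl]acetaldehyde; 12 tert-butyl{[(2E)-3-methylpenta-2,4-dien-1-yl]oxy}diphenylsilane
Product: 14 (5S,6S,7S,10S)-15-{[tert-butyl(diphenyl)silyl]oxy}-6-[(triethylsilyl)oxy]labda-8,13(E)-dien-7-ol, via B-alkyl-9-borabicyclononane 13 (not isolated)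
Conditions: 12 (1.6 equiv), (9-BBN-H)2 (0.75 equiv), THF, 0 °C to rt; then 9 (1.0 equiv), Pd2(dba)3 (5 mol %), PCy3 (20 mol %), THF/MeOH 4:1, 60 °C
Reagents that add atoms: none
Why: Proposed new method: zerovalent palladium binds the C8≡C9 alkyne of 9 and the electron-rich alkyne–metal unit attacks the C7 aldehyde through C8 on the face opposite to the metal, as in the known palladium-catalysed anti-selective ("anti-Wacker"-type) arylative cyclization of 5-alkynals with arylboronic acids, giving a trans-alkenyl divalent palladium alkoxide; the alkoxide (or methoxide) activates borane 13, the C11 alkyl group passes to palladium, and C(sp2)–C(sp3) reductive elimination forms C9–C11 and returns the catalyst. Ring B closes in a 6-endo-dig mode through C7–C8, the 5-exo alternative at C9 being disfavoured by the adjacent quaternary C10. The only new stereocentre, C7, is set in a chair-like transition state trans-fused to ring A, where the carbonyl oxygen should sit pseudoaxial (α), anti to the axial C6–OSiEt3 bond (dipole minimisation) and clear of developing A(1,2) strain with the C17 methyl, giving 7S. The step needs anti rather than syn addition so that C7 and C10 end cis on the olefin, and the substrate secures this because only the anti adduct can hold an endocyclic C8=C9 bond in a six-membered ring. The new elements relative to precedent are alkyl (not aryl) transfer from a 9-BBN borane, generated by terminal hydroboration of diene 12 with the diene in excess so that no B–H remains, and the neopentyl-type C9.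

Step 11
Reactants: 14 (5S,6S,7S,10S)-15-{[tert-butyl(diphenyl)silyl]oxy}-6-[(triethylsilyl)oxy]labda-8,13(E)-dien-7-ol
Product: 15 (5S,6S,7S,10S)-15-{[tert-butyl(diphenyl)silyl]oxy}labda-8,13(E)-diene-6,7-diol
Conditions: pyridinium p-toluenesulfonate (cat.), MeOH/CH2Cl2, 0 °C to rt
Reagents that add atoms: none
Why: Acid-catalysed methanolysis should remove the triethylsilyl ether selectively, since the tert-butyldiphenylsilyl ether is far more stable to mild acid.

Step 12
Reactants: 15 (5S,6S,7S,10S)-15-{[tert-butyl(diphenyl)silyl]oxy}labda-8,13(E)-diene-6,7-diol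
Product: 16 (5S,6S,7S,10S)-15-{[tert-butyl(diphenyl)silyl]oxy}labda-8,13(E)-diene-6,7-diyl diacetate
Conditions: Ac2O, DMAP, pyridine, 40 °C
Reagents that add atoms: acetic anhydride, CC(=O)OC(C)=O
Why: DMAP-catalysed acylation should esterify both secondary alcohols (gentle heating for the hindered axial 6-OH) without affecting any stereocentre.

Step 13
Reactants: 16 (5S,6S,7S,10S)-15-{[tert-butyl(diphenyl)silyl]oxy}labda-8,13(E)-diene-6,7-diyl diacetate
Product: 17 (5S,6S,7S,10S)-15-hydroxylabda-8,13(E)-diene-6,7-diyl diacetate (6β,7α-diacetoxy; CNP0187815.1)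
Conditions: HF·pyridine, pyridine, THF, rt
Reagents that add atoms: none
Why: Fluoride-driven Si–O cleavage under buffered, mildly acidic conditions should free the primary allylic alcohol while both acetates and the allylic C7 ester stay intact.

**Compound list**
1 | 2,4,4-trimethylcyclohex-2-en-1-one | CC1=CC(C)(C)CCC1=O | starting material
2 | (1R)-2,4,4-trimethylcyclohex-2-en-1-ol | O[C@@H]1CCC(C)(C)C=C1C | intermediate
3 | ethyl {[(1R)-2,4,4-trimethylcyclohex-2-en-1-yl]oxy}acetate | CCOC(=O)CO[C@@H]1CCC(C)(C)C=C1C | intermediate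
4 | ethyl (2S)-2-hydroxy-2-[(1S)-2,6,6-trimethylcyclohex-2-en-1-yl]acetate | CCOC(=O)[C@@H](O)[C@@H]1C(C)=CCCC1(C)C | intermediate
5 | ethyl (2S)-2-hydroxy-2-{(1S,2S)-2,6,6-trimethyl-2-[(trimethylsilyl)ethynyl]cyclohexyl}acetate | CCOC(=O)[C@@H](O)[C@@H]1[C@@](C)(C#C[Si](C)(C)C)CCCC1(C)C | intermediate
6 | ethyl (2S)-2-[(1S,2S)-2-ethynyl-2,6,6-trimethylcyclohexyl]-2-hydroxyacetate | CCOC(=O)[C@@H](O)[C@@H]1[C@@](C)(C#C)CCCC1(C)C | intermediate
7 | ethyl (2S)-2-hydroxy-2-[(1S,2S)-2,6,6-trimethyl-2-(prop-1-yn-1-yl)cyclohexyl]acetate | CCOC(=O)[C@@H](O)[C@@H]1[C@@](C)(C#CC)CCCC1(C)C | intermediate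
8 | ethyl (2S)-2-[(triethylsilyl)oxy]-2-[(1S,2S)-2,6,6-trimethyl-2-(prop-1-yn-1-yl)cyclohexyl]acetate | CCOC(=O)[C@@H](O[Si](CC)(CC)CC)[C@@H]1[C@@](C)(C#CC)CCCC1(C)C | intermediate
9 | (2S)-2-[(triethylsilyl)oxy]-2-[(1S,2S)-2,6,6-trimethyl-2-(prop-1-yn-1-yl)cyclohexyl]acetaldehyde | O=C[C@@H](O[Si](CC)(CC)CC)[C@@H]1[C@@](C)(C#CC)CCCC1(C)C | intermediate
10 | (2E)-3-methylpent-2-en-4-yn-1-ol | C#C/C(C)=C/CO | starting material
11 | tert-butyl{[(2E)-3-methylpent-2-en-4-yn-1-yl]oxy}diphenylsilane | C#C/C(C)=C/CO[Si](c1ccccc1)(c1ccccc1)C(C)(C)C | intermediate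
12 | tert-butyl{[(2E)-3-methylpenta-2,4-dien-1-yl]oxy}diphenylsilane | C=C/C(C)=C/CO[Si](c1ccccc1)(c1ccccc1)C(C)(C)C | intermediate
13 | 9-[(3E)-5-{[tert-butyl(diphenyl)silyl]oxy}-3-methylpent-3-en-1-yl]-9-borabicyclo[3.3.1]nonane | CC(C)(C)[Si](OC/C=C(C)/CCB1C2CCCC1CCC2)(c1ccccc1)c1ccccc1 | intermediate
14 | (5S,6S,7S,10S)-15-{[tert-butyl(diphenyl)silyl]oxy}-6-[(triethylsilyl)oxy]labda-8,13(E)-dien-7-ol (6β-silyloxy, 7α-hydroxy) | CC[Si](CC)(CC)O[C@@H]1[C@@H](O)C(C)=C(CC/C(C)=C/CO[Si](c2ccccc2)(c2ccccc2)C(C)(C)C)[C@@]3(C)CCCC(C)(C)[C@H]13 | intermediate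
15 | (5S,6S,7S,10S)-15-{[tert-butyl(diphenyl)silyl]oxy}labda-8,13(E)-diene-6,7-diol (6β,7α) | O[C@@H]1[C@@H](O)C(C)=C(CC/C(C)=C/CO[Si](c2ccccc2)(c2ccccc2)C(C)(C)C)[C@@]3(C)CCCC(C)(C)[C@H]13 | intermediate
16 | (5S,6S,7S,10S)-15-{[tert-butyl(diphenyl)silyl]oxy}labda-8,13(E)-diene-6,7-diyl diacetate | CC(=O)O[C@@H]1[C@@H](OC(C)=O)C(C)=C(CC/C(C)=C/CO[Si](c2ccccc2)(c2ccccc2)C(C)(C)C)[C@@]3(C)CCCC(C)(C)[C@H]13 | intermediate
17 | (5S,6S,7S,10S)-15-hydroxylabda-8,13(E)-diene-6,7-diyl diacetate (6β,7α-diacetoxylabda-8,13E-dien-15-ol) | CC(=O)O[C@@H]1[C@@H](OC(C)=O)C(C)=C(CC/C(C)=C/CO)[C@@]2(C)CCCC(C)(C)[C@H]12 | target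

**Totals**
Total step count: 13. Longest linear sequence: 11 steps (steps 1–7 and 10–13).

**Steps most likely to fail**

1. Step 10 (Proposed new method). Alkyl transfer from boron to the alkenylpalladium intermediate may be slower than its protonolysis or than β-hydride loss from the alkylpalladium; the borane may reduce the aldehyde; and facial selectivity at C7 may be poor. The fallback sets out from 9 and returns at 15, and keeps C7–C8 as the ring-closing bond in a stepwise, known sequence. Gold-catalysed, formyl-assisted hydration of the alkyne (Ph3PAuNTf2, wet dioxane) should place the carbonyl at C9 and give keto aldehyde F1. Soft enolisation of the ethyl ketone (n-Bu2BOTf, i-Pr2NEt, CH2Cl2, −78 °C) and intramolecular aldol addition to the C7 aldehyde should give the bicyclic β-hydroxy ketone F2. Silylation (Et3SiOTf, 2,6-lutidine) gives bis-silyl ether F3, and KN(SiMe3)2 with PhNTf2 gives enol triflate F4. B-alkyl Suzuki–Miyaura coupling of F4 with borane 13 (Pd(dppf)Cl2, AsPh3, Cs2CO3, DMF/THF/H2O) gives the bis-triethylsilyl labdadiene F5. Methanolysis with pyridinium p-toluenesulfonate removes both triethylsilyl groups and gives diol 15.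

2. Step 4. Trapping of the C10 radical may show poor facial selectivity, and conjugate addition to the sulfone may compete with substitution. The fallback sets out from 4 and returns at 7, and sets C10 by a polar conjugate addition instead. Allylic oxidation at C2 (Rh2(cap)4, t-BuOOH, K2CO3, CH2Cl2) gives enone F6. Nickel-catalysed conjugate addition of dimethyl(prop-1-ynyl)aluminium (Ni(acac)2, i-Bu2AlH, Et2O, −5 °C), which should enter anti to the C5 substituent, gives alkynyl ketone F7. Condensation with 4-methylbenzenesulfonohydrazide gives tosylhydrazone F8, and reduction with catecholborane followed by NaOAc removes the C2 oxygen and gives 7.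

3. Step 3. A competing [1,2]-shift or ester self-condensation of the enolate may occur, and the exo/endo preference that sets C6 may erode. The fallback sets out from 2 and returns at 4, and builds C5–C6 by a [3,3] shift with C6 oxidised afterwards. Johnson–Claisen rearrangement of 2 (triethyl orthoacetate, cat. propionic acid, 140 °C) transfers the C1 configuration to C5 and gives ester F9. Enolate hydroxylation (KN(SiMe3)2, THF, −78 °C, then the enantiomer of (camphorsulfonyl)oxaziridine matched to give 6S) gives 4.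

**Further compounds**
F1 | step 10 | (2S)-2-[(1S,2S)-2,6,6-trimethyl-2-propanoylcyclohexyl]-2-[(triethylsilyl)oxy]acetaldehyde | O=C[C@@H](O[Si](CC)(CC)CC)[C@@H]1[C@@](C)(C(=O)CC)CCCC1(C)C
F2 | step 10 | (3S,4S,4aS,8aS)-3-hydroxy-2,5,5,8a-tetramethyl-4-[(triethylsilyl)oxy]octahydronaphthalen-1(2H)-one (epimers at C2 of the ring, labdane C8) | CC[Si](CC)(CC)O[C@@H]1[C@@H](O)C(C)C(=O)[C@@]2(C)CCCC(C)(C)[C@H]12
F3 | step 10 | (3S,4S,4aS,8aS)-2,5,5,8a-tetramethyl-3,4-bis[(triethylsilyl)oxy]octahydronaphthalen-1(2H)-one | CC[Si](CC)(CC)O[C@@H]1[C@@H](O[Si](CC)(CC)CC)C(C)C(=O)[C@@]2(C)CCCC(C)(C)[C@H]12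
F4 | step 10 | (3S,4S,4aS,8aS)-2,5,5,8a-tetramethyl-3,4-bis[(triethylsilyl)oxy]-3,4,4a,5,6,7,8,8a-octahydronaphthalen-1-yl trifluoromethanesulfonate | CC[Si](CC)(CC)O[C@@H]1[C@@H](O[Si](CC)(CC)CC)C(C)=C(OS(=O)(=O)C(F)(F)F)[C@@]2(C)CCCC(C)(C)[C@H]12
F5 | step 10 | (5S,6S,7S,10S)-15-{[tert-butyl(diphenyl)silyl]oxy}-6,7-bis[(triethylsilyl)oxy]labda-8,13(E)-diene | CC[Si](CC)(CC)O[C@@H]1[C@@H](O[Si](CC)(CC)CC)C(C)=C(CC/C(C)=C/CO[Si](c2ccccc2)(c2ccccc2)C(C)(C)C)[C@@]3(C)CCCC(C)(C)[C@H]13
F6 | step 4 | ethyl (2S)-2-hydroxy-2-[(1S)-2,6,6-trimethyl-4-oxocyclohex-2-en-1-yl]acetate | CCOC(=O)[C@@H](O)[C@@H]1C(C)=CC(=O)CC1(C)C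
F7 | step 4 | ethyl (2S)-2-hydroxy-2-[(1S,2S)-2,6,6-trimethyl-4-oxo-2-(prop-1-yn-1-yl)cyclohexyl]acetate | CCOC(=O)[C@@H](O)[C@@H]1[C@@](C)(C#CC)CC(=O)CC1(C)C
F8 | step 4 | ethyl (2S)-2-hydroxy-2-[(1S,2S)-2,6,6-trimethyl-4-{2-[(4-methylphenyl)sulfonyl]hydrazinylidene}-2-(prop-1-yn-1-yl)cyclohexyl]acetate | CCOC(=O)[C@@H](O)[C@@H]1[C@@](C)(C#CC)CC(=NNS(=O)(=O)c2ccc(C)cc2)CC1(C)C
F9 | step 3 | ethyl 2-[(1S)-2,6,6-trimethylcyclohex-2-en-1-yl]acetate | CCOC(=O)C[C@@H]1C(C)=CCCC1(C)C
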